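**Retrosynthetic overview**
1. Both building blocks are commercial: (−)-sclareol 1 supplies all 20 labdane carbons with C5, C8, C9 and C10 already correct; ethyl 3-phenylpropanoate 2 supplies the acyl group.
2. Key disconnection, C15–O: the primary allylic C–O bond and the ester C–O bond are made in one operation by a 1,3-oxygen transposition of 1 (C13→C15, through the equilibrating primary alcohols 3 (E) and 4 (Z)) coupled to E-selective enzymatic acylation with 2, giving the E-allylic ester 5.
3. Second disconnection, C13–H: catalyst-controlled asymmetric hydrogenation of the C13=C14 bond of 5 sets C13 (S) and gives the target 6.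
4. Ring formation: none; the trans-decalin of 1 is carried through unchanged.

Assumption: the target is read as (13S)-8α-hydroxylabdan-15-yl 3-phenylpropanoate in the normal labdane series (5S,8R,9R,10S, as in natural (−)-sclareol); sclareol, ethyl 3-phenylpropanoate, V-MPS4 and the lipase are taken as commercial.

**Step 1**
Reactants: 1 (−)-sclareol [(13R)-labd-14-ene-8α,13-diol]; 2 ethyl 3-phenylpropanoate
Product: 5 (13E)-8α-hydroxylabd-13-en-15-yl 3-phenylpropanoate, via (13E)-labd-13-ene-8α,15-diol 3 (not isolated), via (13Z)-labd-13-ene-8α,15-diol 4 (not isolated)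
Conditions: V-MPS4 (mesoporous-silica-bound oxovanadium, 3 mol% V), immobilised lipase (one from a commercial panel that favours the E alcohol 3), 2 (5 equiv), 5 Å MS, toluene, 50 °C
Reagents that add atoms: none
Why: Proposed new method: a dynamic kinetic geometric resolution in which the oxovanadium(V) sites reversibly esterify the allylic C13–OH of 1 and relay oxygen from C13 to C15 through a six-membered [3,3]-type oxo shift, so that 1, the E-alcohol 3 and the Z-alcohol 4 interconvert (equilibrium on the side of 1), while the acyl-enzyme formed from the chosen lipase and 2 accepts only a primary alcohol and is expected to prefer the extended E isomer 3 (only CH3 cis to CH2OH, whereas 4 pushes the decalin-bearing arm into the narrow alcohol channel), so that by Curtin–Hammett the material drains to the single E ester 5 with the C15–O bond and the ester C–O bond formed and the tertiary C8–OH untouched; the closest known reaction type is the lipase/oxovanadium dynamic kinetic resolution of secondary allylic alcohols with 1,3-hydroxyl transposition, here moved from enantiomer selection to E/Z selection at a primary carbinol and to a tertiary-to-primary shift on a diol.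

**Step 2**
Reactants: 5 (13E)-8α-hydroxylabd-13-en-15-yl 3-phenylpropanoate
Product: 6 (13S)-8α-hydroxylabdan-15-yl 3-phenylpropanoate (target)
Conditions: [Ir(cod)(L*)]BArF (1 mol%; L* = Pfaltz-type bicyclic pyridyl-phosphinite, the enantiomer that reduces geranyl acetate to (S)-citronellyl acetate), H2 (50 bar), CH2Cl2, 25 °C
Reagents that add atoms: none
Why: Iridium-catalysed asymmetric hydrogenation of a trisubstituted alkene with a cationic Ir–N,P catalyst (precedented for O-acylated farnesol-type allylic esters; arene, ester and tertiary alcohol are not reduced) delivers H2 to the Re face of C13 (C14 > C12 > C16) of the pure E alkene, which sets C13 as S under catalyst control because the decalin stereocentres are too remote to interfere.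

**Compound list**
1 | (−)-sclareol, (13R)-labd-14-ene-8α,13-diol | C=C[C@](C)(O)CC[C@@H]1[C@@]2(C)CCCC(C)(C)[C@@H]2CC[C@@]1(C)O | starting material
2 | ethyl 3-phenylpropanoate | CCOC(=O)CCc1ccccc1 | starting material
3 | (13E)-labd-13-ene-8α,15-diol | C/C(=C\CO)CC[C@@H]1[C@@]2(C)CCCC(C)(C)[C@@H]2CC[C@@]1(C)O | intermediate
4 | (13Z)-labd-13-ene-8α,15-diol | C/C(=C/CO)CC[C@@H]1[C@@]2(C)CCCC(C)(C)[C@@H]2CC[C@@]1(C)O | intermediate
5 | (13E)-8α-hydroxylabd-13-en-15-yl 3-phenylpropanoate | C/C(=C\COC(=O)CCc1ccccc1)CC[C@@H]1[C@@]2(C)CCCC(C)(C)[C@@H]2CC[C@@]1(C)O | intermediate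
6 | (13S)-8α-hydroxylabdan-15-yl 3-phenylpropanoate; (3S)-5-[(1R,2R,4aS,8aS)-2-hydroxy-2,5,5,8a-tetramethyldecahydronaphthalen-1-yl]-3-methylpentyl 3-phenylpropanoate | C[C@H](CCOC(=O)CCc1ccccc1)CC[C@@H]1[C@@]2(C)CCCC(C)(C)[C@@H]2CC[C@@]1(C)O | target

**Step count and risks**
Total steps: 2. Longest linear sequence: 2 (1 → 5 → 6). The route has only two steps, so both are ranked; there is no third step.

Risk 1, step 1 (the proposed new step). Three things can go wrong:
- The lipase may not discriminate 3 from 4 well enough, which would carry Z ester into step 2 and give the 13R epimer.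
- The C8–OH may trap the ionising allyl vanadate at C13 and give 8,13-epoxylabd-14-enes (manoyl oxides) irreversibly.
- The tertiary-to-primary shift may be slow on this hindered diol.

Fallback with known chemistry, setting out from 1 and coming back at 5: acetylate both tertiary hydroxyls (AcCl, PhNMe2, CH2Cl2) to sclareol 8,13-diacetate F1. A Pd(II)-catalysed [3,3] allylic acetate transposition (PdCl2(MeCN)2, THF, 23 °C) then gives (13E)-labd-13-ene-8α,15-diyl diacetate F2, mainly E. KOH in MeOH–H2O at reflux removes both acetates to give diol 3, which is freed from the minor Z diol 4 by recrystallisation or AgNO3–silica chromatography. The lipase with 2 (5 Å MS, toluene, no vanadium) acylates only the primary hydroxyl and returns to 5.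

Risk 2, step 2. The acidic iridium hydrides may cyclise the C8–OH onto C13 or cleave the allylic C–O bond, and face selectivity on this purely alkyl-substituted alkene may fall short.

Fallback, setting out from 5 and coming back at 6: methanolysis (K2CO3, MeOH) gives the free E-diol 3. Noyori hydrogenation of the allylic alcohol with Ru(OAc)2[(R)-BINAP] (H2 50–100 atm, MeOH) gives (13S)-labdane-8α,15-diol F3; the sense is the one by which geraniol gives (S)-citronellol. CAL-B with 2 (5 Å MS, toluene) acylates the primary hydroxyl selectively to give 6.

**Further compounds**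
F1 | step 1 | sclareol 8,13-diacetate | C=C[C@](C)(OC(C)=O)CC[C@@H]1[C@@]2(C)CCCC(C)(C)[C@@H]2CC[C@@]1(C)OC(C)=O
F2 | step 1 | (13E)-labd-13-ene-8α,15-diyl diacetate | C/C(=C\COC(C)=O)CC[C@@H]1[C@@]2(C)CCCC(C)(C)[C@@H]2CC[C@@]1(C)OC(C)=O
F3 | step 2 | (13S)-labdane-8α,15-diol | C[C@H](CCO)CC[C@@H]1[C@@]2(C)CCCC(C)(C)[C@@H]2CC[C@@]1(C)O
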